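**Plan**

1. Retrosynthesis: the three phenols are masked as MOM ethers (12), and the depside is cut at the bond between the ester oxygen and C4 of ring A, giving ring B acid 6 and ring A bromide 10.
2. Enabling feature: in ring A (C1 CO2Me, C2 OH, C6 CH3) the depside oxygen sits on C4, para to the ester and flanked by C3-H and C5-H. The ring B carboxyl carbon C1' is buried between C2'-OH and C6'-CH3 (C3' CH3, C4' OH, C5' Cl), so arylating the carboxylate oxygen at C4 avoids any attack at that carbonyl.
3. Ring B: 2,5-dimethylresorcinol 1 is formylated, chlorinated, MOM-protected and oxidised to acid 6 (steps 1-4).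
4. Ring A: methyl 4-bromo-2-methylbenzoate 7 is hydroxylated ortho to the ester and MOM-protected to bromide 10 (steps 5-6).
5. Both rings are bought as arenes and no ring is formed. They are joined in step 7 and the MOM ethers are removed in step 8.
6. Stereochemistry: the target has no stereocentre, so none has to be set.

Key step: step 7

Assumption: 1 and 7 are taken as commercial; "ring A" is the methyl benzoate ring and "ring B" the chlorinated acyl ring, with primed locants counted from its carboxyl carbon.

**Route**

Step 1
Reactants: 1 2,5-dimethylbenzene-1,3-diol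
Product: 3 2,4-dihydroxy-3,6-dimethylbenzaldehyde, via aryl iminium chloride 2 (not isolated)
Conditions: POCl3, DMF, 0 °C to rt; then H2O, 50 °C
Reagents that add atoms: N,N-dimethylformamide, CN(C)C=O; water, O
Why: Vilsmeier-Haack formylation, in which the chloroiminium ion made from DMF and POCl3 should attack C4 of 1 (ortho to one hydroxyl, para to the other, equivalent to C6), the iminium group of 2 deactivates the ring against a second attack, and warm water hydrolyses 2 to aldehyde 3.

Step 2
Reactants: 3 2,4-dihydroxy-3,6-dimethylbenzaldehyde
Product: 4 3-chloro-4,6-dihydroxy-2,5-dimethylbenzaldehyde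
Conditions: SO2Cl2 (1.05 equiv), Et2O, 0 °C to rt
Reagents that add atoms: sulfuryl chloride, O=S(=O)(Cl)Cl
Why: Electrophilic aromatic chlorination, in which C5 of 3 is the only ring carbon still bearing hydrogen and is ortho to the C4 hydroxyl and para to the C2 hydroxyl, so one equivalent of SO2Cl2 should substitute there as it does with related resorcylaldehydes.

Step 3
Reactants: 4 3-chloro-4,6-dihydroxy-2,5-dimethylbenzaldehyde
Product: 5 3-chloro-4,6-bis(methoxymethoxy)-2,5-dimethylbenzaldehyde
Conditions: NaH, MOMCl, DMF, 0 °C to rt
Reagents that add atoms: chloromethyl methyl ether, COCCl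
Why: Williamson-type O-alkylation, in which NaH turns both phenols, the chelated one included, into phenoxides that displace chloride from MOMCl while the non-enolisable aldehyde is left alone.

Step 4
Reactants: 5 3-chloro-4,6-bis(methoxymethoxy)-2,5-dimethylbenzaldehyde
Product: 6 3-chloro-4,6-bis(methoxymethoxy)-2,5-dimethylbenzoic acid
Conditions: NaClO2, NaH2PO4, 2-methyl-2-butene, t-BuOH/H2O, rt; work-up at pH 4
Reagents that add atoms: sodium chlorite, [Na+].[O-]Cl=O
Why: Pinnick oxidation, in which chlorous acid adds to the hindered aldehyde and fragments to the acid and HOCl that 2-methyl-2-butene scavenges, and the buffered medium should be tolerated by the aryl MOM ethers and cannot chlorinate the fully substituted ring.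

Step 5
Reactants: 7 methyl 4-bromo-2-methylbenzoate
Product: 9 methyl 4-bromo-2-hydroxy-6-methylbenzoate, via aryl trifluoroacetate 8 (not isolated)
Conditions: [RuCl2(p-cymene)]2 (2.5 mol%), K2S2O8, TFA/TFAA, 80 °C; then aq NaHCO3
Reagents that add atoms: trifluoroacetic acid, OC(=O)C(F)(F)F
Why: Ester-directed ruthenium-catalysed C-H oxygenation, in which the ester carbonyl should guide carboxylate-assisted ruthenation by divalent ruthenium to C6 (the only free ortho position of 7), persulfate oxidation to tetravalent ruthenium and C-O reductive elimination give trifluoroacetate 8 that resists further oxidation and is hydrolysed on work-up, and the aryl bromide is inert to this acidic oxidative medium.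

Step 6
Reactants: 9 methyl 4-bromo-2-hydroxy-6-methylbenzoate
Product: 10 methyl 4-bromo-2-(methoxymethoxy)-6-methylbenzoate
Conditions: NaH, MOMCl, THF/DMF, 0 °C to rt
Reagents that add atoms: chloromethyl methyl ether, COCCl
Why: Williamson-type O-alkylation, in which deprotonation breaks the salicylate hydrogen bond and the phenoxide should be alkylated by MOMCl faster than anything happens at the methyl ester or the aryl bromide.

Step 7
Reactants: 6 3-chloro-4,6-bis(methoxymethoxy)-2,5-dimethylbenzoic acid (1.3 equiv); 10 methyl 4-bromo-2-(methoxymethoxy)-6-methylbenzoate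
Product: 12 methyl 4-{[3-chloro-4,6-bis(methoxymethoxy)-2,5-dimethylbenzoyl]oxy}-2-(methoxymethoxy)-6-methylbenzoate, via tetrabutylammonium carboxylate 11 (not isolated)
Conditions: Bu4NOH (1 equiv to 6), MeCN/H2O, evaporate with toluene; then 10, NiBr2(dme) (10 mol%), 4,4'-di-tert-butyl-2,2'-bipyridine (12 mol%), DMA, undivided cell, graphite felt anode, nickel foam cathode, constant current, rt
Reagents that add atoms: none
Why: Cathodic reduction of the NiBr2/bipyridine complex gives low-valent nickel that inserts into the C4-Br bond of 10, carboxylate 11 displaces bromide on the resulting divalent arylnickel species, and anodic oxidation to trivalent nickel triggers C(aryl)-O reductive elimination, releasing monovalent nickel that re-enters the cycle. The closest known reaction type is the nickel-catalysed esterification of aryl bromides with carboxylic acids under paired electrolysis (and its photoredox counterpart), which accepts benzoic acids and electron-poor aryl bromides. No ring is closed and no stereocentre is created; the step only joins ring A to ring B through the O-C4 bond. The step needs C-Br to react and not the C-Cl bond of ring B, and that chloride, on an electron-rich ring with substituents on both neighbouring carbons, should be inert to low-valent nickel at room temperature, whereas the bromide para to CO2Me is activated. The carboxylate must also survive the anode, which should hold because the nickel carboxylate complex is oxidised at a potential well below that needed for Kolbe-type oxidation of an aromatic carboxylate or for oxidation of the MOM-protected arene. The bulk of ring B should not matter, because the bond is made at the carboxylate oxygen, which lies outside the C2'-OMOM and C6'-CH3 groups, and at C4 of ring A, which has hydrogen on both neighbours.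

Step 8
Reactants: 12 methyl 4-{[3-chloro-4,6-bis(methoxymethoxy)-2,5-dimethylbenzoyl]oxy}-2-(methoxymethoxy)-6-methylbenzoate
Product: 13 methyl 4-[(3-chloro-4,6-dihydroxy-2,5-dimethylbenzoyl)oxy]-2-hydroxy-6-methylbenzoate
Conditions: 3 M aq HCl, THF, 40 °C
Reagents that add atoms: none
Why: Acid-catalysed acetal hydrolysis, in which the three MOM ethers ionise to oxocarbenium ions that water captures, while the aryl benzoate (shielded on both sides of its carbonyl) and the methyl ester should not hydrolyse in dilute acid at this temperature.

**Compound list**

1 | 2,5-dimethylbenzene-1,3-diol | Cc1cc(O)c(C)c(O)c1 | starting material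
2 | N-[(2,4-dihydroxy-3,6-dimethylphenyl)methylidene]-N-methylmethanaminium chloride | C[N+](C)=Cc1c(C)cc(O)c(C)c1O.[Cl-] | intermediate (not isolated)
3 | 2,4-dihydroxy-3,6-dimethylbenzaldehyde | O=Cc1c(C)cc(O)c(C)c1O | intermediate
4 | 3-chloro-4,6-dihydroxy-2,5-dimethylbenzaldehyde | O=Cc1c(C)c(Cl)c(O)c(C)c1O | intermediate
5 | 3-chloro-4,6-bis(methoxymethoxy)-2,5-dimethylbenzaldehyde | O=Cc1c(C)c(Cl)c(OCOC)c(C)c1OCOC | intermediate
6 | 3-chloro-4,6-bis(methoxymethoxy)-2,5-dimethylbenzoic acid | OC(=O)c1c(C)c(Cl)c(OCOC)c(C)c1OCOC | intermediate
7 | methyl 4-bromo-2-methylbenzoate | COC(=O)c1ccc(Br)cc1C | starting material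
8 | methyl 4-bromo-2-methyl-6-[(trifluoroacetyl)oxy]benzoate | COC(=O)c1c(C)cc(Br)cc1OC(=O)C(F)(F)F | intermediate (not isolated)
9 | methyl 4-bromo-2-hydroxy-6-methylbenzoate | COC(=O)c1c(C)cc(Br)cc1O | intermediate
10 | methyl 4-bromo-2-(methoxymethoxy)-6-methylbenzoate | COCOc1cc(Br)cc(C)c1C(=O)OC | intermediate
11 | tetrabutylammonium 3-chloro-4,6-bis(methoxymethoxy)-2,5-dimethylbenzoate | CCCC[N+](CCCC)(CCCC)CCCC.[O-]C(=O)c1c(C)c(Cl)c(OCOC)c(C)c1OCOC | intermediate (not isolated)
12 | methyl 4-{[3-chloro-4,6-bis(methoxymethoxy)-2,5-dimethylbenzoyl]oxy}-2-(methoxymethoxy)-6-methylbenzoate | COC(=O)c1c(C)cc(OC(=O)c2c(C)c(Cl)c(OCOC)c(C)c2OCOC)cc1OCOC | intermediate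
13 | methyl 4-[(3-chloro-4,6-dihydroxy-2,5-dimethylbenzoyl)oxy]-2-hydroxy-6-methylbenzoate | COC(=O)c1c(C)cc(OC(=O)c2c(C)c(Cl)c(O)c(C)c2O)cc1O | target

**Step count**

Total steps: 8. Longest linear sequence: 6 steps (steps 1, 2, 3, 4, 7, 8).

**Steps most likely to fail**

Step 7. The bulky carboxylate may capture the arylnickel intermediate too slowly, so that protodebromination or reductive homocoupling consumes the bromide, or the electron-rich ring B may be degraded at the anode. The fallback keeps the same O-C4 bond but forms it oxidatively with copper; it sets out from 10 and returns at 12. Bromide 10 would be borylated with B2pin2, Pd(dppf)Cl2 and KOAc in dioxane at 90 °C to methyl 2-(methoxymethoxy)-6-methyl-4-(4,4,5,5-tetramethyl-1,3,2-dioxaborolan-2-yl)benzoate F1. The pinacol ester would be cleaved with NaIO4 and NH4OAc in aqueous acetone to [4-(methoxycarbonyl)-3-(methoxymethoxy)-5-methylphenyl]boronic acid F2. F2 would then be coupled with acid 6 in a Chan-Lam O-arylation (Cu(OTf)2, urea, EtOAc, 60 °C, air), the urea buffering the medium so that the MOM ethers persist, to give 12.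

Step 5. C-H ruthenation of the twisted, electron-poor benzoate may stall, or the substrate may be degraded oxidatively at 80 °C. The fallback replaces direct oxygenation by directed borylation and oxidation; it sets out from 7 and returns at 9. Ester-directed ortho C-H borylation of 7 with [Ir(OMe)(cod)]2, P[3,5-(CF3)2C6H3]3 and B2pin2 in octane at 80 °C should give methyl 4-bromo-2-methyl-6-(4,4,5,5-tetramethyl-1,3,2-dioxaborolan-2-yl)benzoate F3, since C6 is the only position the ester can direct to and the other ring hydrogens are flanked by bromine. Oxidation of F3 with NaBO3·4H2O in THF/H2O at rt should then deliver phenol 9.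

Step 2. The free resorcinol may be over-chlorinated, or attacked at the methyl-bearing carbon between the two hydroxyls, which would give dearomatised chlorodienones. The fallback removes the free phenols before chlorination; it sets out from 3 and returns at 5. Aldehyde 3 would be protected with NaH and MOMCl in DMF to 2,4-bis(methoxymethoxy)-3,6-dimethylbenzaldehyde F4, which cannot form a dienone. F4 would then be chlorinated at its single free ring position (ortho to one MOM ether, para to the other) with N-chlorosuccinimide in DMF at 40 °C under neutral conditions to give 5.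

**Further compounds**

F1 | step 7 | methyl 2-(methoxymethoxy)-6-methyl-4-(4,4,5,5-tetramethyl-1,3,2-dioxaborolan-2-yl)benzoate | COCOc1cc(B2OC(C)(C)C(C)(C)O2)cc(C)c1C(=O)OC
F2 | step 7 | [4-(methoxycarbonyl)-3-(methoxymethoxy)-5-methylphenyl]boronic acid | COCOc1cc(B(O)O)cc(C)c1C(=O)OC
F3 | step 5 | methyl 4-bromo-2-methyl-6-(4,4,5,5-tetramethyl-1,3,2-dioxaborolan-2-yl)benzoate | COC(=O)c1c(C)cc(Br)cc1B1OC(C)(C)C(C)(C)O1
F4 | step 2 | 2,4-bis(methoxymethoxy)-3,6-dimethylbenzaldehyde | O=Cc1c(C)cc(OCOC)c(C)c1OCOC
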